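**Retrosynthetic overview**

1. The target is the C2-symmetric syn head-to-tail cyclobutane dimer of the pyranocoumarin seselin. Both cyclobutane bonds (C3–C4' and C4–C3') are cut last, leaving two identical tricyclic halves.
2. Enabling feature: the C2 axis through the cyclobutane centre places the two benzylic pyran carbons C10 and C10' (the sp2 CH on the arene next to the lactone oxygen) side by side, about 4 Å apart in the reacting stack. As (S)-carbinols they accept a one-atom O–Si–O bridge that enforces head-to-tail, syn and one facial pairing.
3. After the cycloaddition one acid step erases the bridge and both carbinol centres (two-directional double elimination) and regenerates both chromene C=C bonds.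
4. Ring order: lactone ring (present in umbelliferone) → dihydropyranone ring (Fries rearrangement, Kabbe annulation) → asymmetric ketone reduction and silaketal coupling → cyclobutane, closed last.

Key step: step 6

Remark on the chemistry: locants follow seselin numbering (C2 lactone carbonyl, C3=C4 coumarin olefin, O7, C8 gem-dimethyl carbon, C9, C10 benzylic pyran carbon); primes mark the second half.

**Route**

Step 1
Reactants: 1 umbelliferone (7-hydroxycoumarin)
Product: 2 7-acetoxycoumarin
Conditions: Ac2O, pyridine, rt
Reagents that add atoms: acetic anhydride CC(=O)OC(C)=O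
Why: Standard O-acetylation of a phenol with an anhydride and pyridine.

Step 2
Reactants: 2 7-acetoxycoumarin
Product: 3 8-acetyl-7-hydroxycoumarin
Conditions: AlCl3 (3 equiv), neat melt, 150–160 °C; then ice/aq. HCl
Reagents that add atoms: none
Why: Fries rearrangement, in which the AlCl3-bound acylium should migrate to C8, the ortho position between the two oxygen-bearing carbons that is favoured for 7-acyloxycoumarins, the chelated ortho-hydroxy ketone being the thermodynamic sink (a minor C6 isomer would be removed by crystallisation).

Step 3
Reactants: 3 8-acetyl-7-hydroxycoumarin; 4 acetone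
Product: 6 dihydroseselin-10-one (8,8-dimethyl-8,9-dihydro-2H,10H-pyrano[2,3-f]chromene-2,10-dione), via hydroxy-enone 5 (not isolated)
Conditions: acetone (10 equiv), pyrrolidine (0.5 equiv), MeOH, 60 °C
Reagents that add atoms: none
Why: Kabbe chromanone synthesis, in which pyrrolidine-mediated crossed aldol condensation of the methyl ketone with acetone gives the β,β-dimethyl enone 5 and the ortho phenol closes the dihydropyranone by 6-endo oxa-Michael addition; no stereocentre is formed.

Step 4
Reactants: 6 dihydroseselin-10-one
Product: 7 (10S)-10-hydroxy-8,8-dimethyl-9,10-dihydro-2H,8H-pyrano[2,3-f]chromen-2-one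
Conditions: RuCl[(S,S)-TsDPEN](p-cymene) (1 mol%), HCO2H/Et3N (5:2), DMF, 40 °C
Reagents that add atoms: none
Why: Noyori–Ikariya asymmetric transfer hydrogenation, in which the Ru hydride delivers hydride to the ketone face fixed by the CH/π contact between the η6-arene and the fused aryl ring, which with the (S,S)-ligand should give the (S)-carbinol as for 4-chromanone and 1-tetralone, while the coumarin lactone and its C3=C4 bond are not reduced under formate conditions.

Step 5
Reactants: 7 (10S)-chromanol (2 equiv)
Product: 9 diisopropylbis{[(10S)-8,8-dimethyl-2-oxo-9,10-dihydro-2H,8H-pyrano[2,3-f]chromen-10-yl]oxy}silane, via chlorosilyl ether 8 (not isolated)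
Conditions: iPr2SiCl2 (0.5 equiv), imidazole (2.5 equiv), DMAP (cat.), DMF, 0 °C → rt
Reagents that add atoms: dichlorodiisopropylsilane CC(C)[Si](Cl)(Cl)C(C)C
Why: Silyl ether (silaketal) formation at the secondary benzylic hydroxyl, in which the second Si–Cl displacement is slower but driven by imidazole/DMAP, no stereocentre is touched, and any heterochiral (R,S) silaketal from residual (R)-7 is a separable diastereomer, which should raise the enantiopurity of 9.

Step 6
Reactants: 9 bis[(10S)-chromanyloxy]diisopropylsilane
Product: 10 silylene-bridged syn head-to-tail cyclobutane dimer (10,10'-O,O'-diisopropylsilanediyl ether of 11; 3S,4R,3'S,4'R,10S,10'S; all four cyclobutane H cis)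
Conditions: hν (350 nm, Pyrex), degassed MeCN (1 mM), rt
Reagents that add atoms: none
Why: Excitation of one 7-alkoxycoumarin chromophore (S1) should give an intramolecular excimer with the ground-state half held by the C10–O–Si–O–C10' hinge, which collapses by [2π+2π] photocycloaddition to the cyclobutane (bonds C3–C4' and C4–C3'); a triplet 1,4-biradical, if it intervenes, can only close to the same product or revert. The closest known reaction type is the tethered (silicon-tethered) intramolecular [2+2] photodimerisation of coumarins and cinnamates. The cyclobutane closes by suprafacial [2+2] across two endocyclic cis olefins, which fixes both lactone/cyclobutane fusions as cis, and a temporary 14-membered silicon-containing ring results at the same time. The four new stereocentres are controlled by the two (S)-C10 centres: each C10–O bond stays on one face of its coumarin in either half-chair, so a one-atom O–Si–O bridge (O···O about 2.7 Å) fits only a stack in which these two faces look at each other, and bonding on those faces gives the (3S,4R,3'S,4'R) cyclobutane. The step needs head-to-tail over head-to-head, syn over anti and one facial pairing: anti stacks put C10 and C10' more than 8 Å apart, the head-to-head stack turns one oxygen away from its partner and forces the two gem-dimethyl groups onto each other, and the opposite facial pairing turns both oxygens outward, so only the C2-symmetric syn head-to-tail stack with silicon on the C2 axis is within reach. High dilution should suppress intermolecular dimerisation, and at 350 nm the product no longer absorbs, so cycloreversion should not compete.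

Step 7
Reactants: 10 silylene-bridged cyclobutane dimer
Product: 12 target: syn head-to-tail cyclobutane dimer of seselin (3S,4R,3'S,4'R), via bis-chromanol 11 (not isolated)
Conditions: p-TsOH·H2O (0.5 equiv), toluene, 80 °C
Reagents that add atoms: none
Why: Acid-catalysed silaketal hydrolysis followed by E1 dehydration of benzylic chromanols, in which each C10 cation is stabilised by the ortho pyran oxygen and loses H-9, the only β-hydrogen, to give the conjugated 2,2-dimethylchromene, so the bridge and both C10 auxiliary centres disappear while the cyclobutane centres, locked by the two cis-fused lactones, are not touched.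

**Compound list**

1 | umbelliferone (7-hydroxycoumarin) | Oc1ccc2ccc(=O)oc2c1 | starting material
2 | 7-acetoxycoumarin | CC(=O)Oc1ccc2ccc(=O)oc2c1 | intermediate
3 | 8-acetyl-7-hydroxycoumarin | CC(=O)c1c(O)ccc2ccc(=O)oc12 | intermediate
4 | acetone | CC(C)=O | starting material
5 | 7-hydroxy-8-(3-methylbut-2-enoyl)coumarin (hydroxy-enone, not isolated) | CC(C)=CC(=O)c1c(O)ccc2ccc(=O)oc12 | intermediate
6 | 8,8-dimethyl-8,9-dihydro-2H,10H-pyrano[2,3-f]chromene-2,10-dione (dihydroseselin-10-one) | CC1(C)CC(=O)c2c(O1)ccc1ccc(=O)oc21 | intermediate
7 | (10S)-10-hydroxy-8,8-dimethyl-9,10-dihydro-2H,8H-pyrano[2,3-f]chromen-2-one | CC1(C)C[C@H](O)c2c(O1)ccc1ccc(=O)oc21 | intermediate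
8 | chloro(diisopropyl)silyl ether of 7 (10S; not isolated) | CC(C)[Si](Cl)(C(C)C)O[C@H]1CC(C)(C)Oc2ccc3ccc(=O)oc3c21 | intermediate
9 | diisopropylbis{[(10S)-8,8-dimethyl-2-oxo-9,10-dihydro-2H,8H-pyrano[2,3-f]chromen-10-yl]oxy}silane | CC(C)[Si](C(C)C)(O[C@H]1CC(C)(C)Oc2ccc3ccc(=O)oc3c21)O[C@H]1CC(C)(C)Oc2ccc3ccc(=O)oc3c21 | intermediate
10 | silylene-bridged syn head-to-tail cyclobutane dimer; C3–C4' and C4–C3' bonded, all four cyclobutane H cis, both C10–O bonds on the inner faces, Si on the C2 axis; (3S,4R,3'S,4'R,10S,10'S) | CC1(C)C[C@H](O[Si]6(C(C)C)C(C)C)c2c(ccc3c2OC(=O)[C@H]2[C@@H]3[C@H]3C(=O)Oc4c5c(ccc4[C@H]32)OC(C)(C)C[C@@H]5O6)O1 | intermediate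
11 | (10S,10'S)-10,10'-dihydroxy-9,9',10,10'-tetrahydro derivative of 12 (bis-chromanol; cyclobutane 3S,4R,3'S,4'R; not isolated) | CC1(C)C[C@H](O)c2c(ccc3c2OC(=O)[C@H]2[C@@H]3[C@H]3C(=O)Oc4c5c(ccc4[C@H]32)OC(C)(C)C[C@@H]5O)O1 | intermediate
12 | CNP0167575.1: syn head-to-tail cyclobutane dimer of seselin, C3–C4' and C4–C3' bonded, all four cyclobutane H cis, C2-symmetric, (3S,4R,3'S,4'R) | CC1(C)C=Cc2c(ccc3c2OC(=O)[C@H]2[C@@H]3[C@H]3C(=O)Oc4c5c(ccc4[C@H]32)OC(C)(C)C=C5)O1 | target

**Step count**

Total steps: 7. Longest linear sequence: 7 (from umbelliferone 1).

**Steps most likely to fail**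

Step 6. The folded, stacked conformer may be too sparsely populated, so that excited-state decay, intermolecular dimerisation or slow photodegradation could outrun the intramolecular cycloaddition. The fallback gives up the tether and sets out from chromanol 7. Dehydration (p-TsOH, toluene, 80 °C) should give seselin F1. Irradiation of F1 (350 nm, CH2Cl2, BF3·OEt2 0.3 equiv) uses the known Lewis-acid-catalysed coumarin photodimerisation, which favours the syn head-to-tail dimer, and should give the racemate, that is 12 together with the enantiomer of 12 F2. Preparative chiral-phase HPLC then separates the two, and the fallback comes back to the route at 12.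

Step 7. Under hot acid the newly formed electron-rich chromene double bonds could undergo cationic oligomerisation, or the second elimination could stall. The fallback sets out from 10 and avoids strong acid. Fluoride desilylation (HF·pyridine, THF, 0 °C) should give bis-chromanol 11, which is isolated. Mesylation (MsCl, Et3N, CH2Cl2, 0 °C) should give the bis(methanesulfonate) F3, which is not isolated and should lose methanesulfonic acid on addition of DBU at rt. The fallback comes back to the route at 12.

Step 3. Pyrrolidine could add to or open the coumarin lactone, or acetone self-condensation could outrun the crossed aldol. The fallback sets out from umbelliferone 1 and bypasses 2 and 3. Acylation with 3-methylbut-2-enoyl chloride (Et3N, CH2Cl2, 0 °C) should give 2-oxo-2H-chromen-7-yl 3-methylbut-2-enoate F4. Fries rearrangement of F4 (AlCl3, 130 °C) should move the acyl group to C8, giving the same hydroxy-enone 5, which closes in the flask by oxa-Michael addition. The fallback comes back to the route at 6.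

Further compounds
F1 | step 6 | seselin (8,8-dimethyl-2H,8H-pyrano[2,3-f]chromen-2-one) | CC1(C)C=Cc2c(O1)ccc1ccc(=O)oc21
F2 | step 6 | enantiomer of 12 (3R,4S,3'R,4'S) | CC1(C)C=Cc2c(ccc3c2OC(=O)[C@@H]2[C@H]3[C@@H]3C(=O)Oc4c5c(ccc4[C@@H]32)OC(C)(C)C=C5)O1
F3 | step 7 | 10,10'-bis(methanesulfonate) of 11 (10S,10'S) | CC1(C)C[C@H](OS(C)(=O)=O)c2c(ccc3c2OC(=O)[C@H]2[C@@H]3[C@H]3C(=O)Oc4c5c(ccc4[C@H]32)OC(C)(C)C[C@@H]5OS(C)(=O)=O)O1
F4 | step 3 | 2-oxo-2H-chromen-7-yl 3-methylbut-2-enoate | CC(C)=CC(=O)Oc1ccc2ccc(=O)oc2c1
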